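**Plan**
1. Feature used: rings A and B of the pterocarpan, together with C6, C6a and C11a, form a 3-aryl-1-benzopyrylium (isoflavylium) ion that differs from the target by one hydride. The D-ring oxygen O11, the 2'-OH of that ion, reaches C11a (pyrylium C4) through a five-membered ring.
2. Cuts: first O11–C11a plus the C6–H and C6a–H bonds (13 back to cation 10, its lactol 9 and coumarin 8). Then C6a=C11a and O5–C6 (8 back to salicylaldehyde 5 and arylacetic acid 7). Last, the O–CMe2 and C2–CH2 bonds of ring E (5 back to phloroglucinaldehyde 1 and prenal 3).
3. Forward order of rings: A and D are bought. E is annulated on the 4-O-benzyl ether of 1, which forces its oxygen next to the formyl carbon (later C1). B is closed by a Perkin condensation that also attaches D. C is closed in the last step.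
4. Stereochemistry: nothing is stereogenic before the last step. There a chiral phosphoric acid sets C6a by protonation, and the equilibrating centre C11a is locked cis to it when a Hantzsch ester reduces C6.

Key step: step 7

Assumption: the sense of induction of the chiral acid cannot be derived from precedent, so the hand of TRIP that gives the (6aS,11aS) series is to be established on the first run.
Numbering: pterocarpan numbering is used for 10–13, chromane or coumarin numbering for the earlier compounds.

**Step 1**
Reactants: 1 2,4,6-trihydroxybenzaldehyde
Product: 2 4-(benzyloxy)-2,6-dihydroxybenzaldehyde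
Conditions: BnBr (1.0 equiv), K2CO3 (1.0 equiv), DMF, 0 °C → rt
Reagents that add atoms: benzyl bromide, BrCc1ccccc1
Why: Williamson etherification with one equivalent of base, in which the 4-OH (para to the formyl group, a vinylogous carboxylic acid, and the only hydroxyl not chelated to the carbonyl oxygen) is ionised and alkylated first, as is usual for phloroglucinaldehyde and phloroacetophenone.

**Step 2**
Reactants: 2 4-(benzyloxy)-2,6-dihydroxybenzaldehyde; 3 3-methylbut-2-enal (prenal)
Product: 4 5-(benzyloxy)-7-hydroxy-2,2-dimethyl-2H-chromene-8-carbaldehyde
Conditions: Ca(OH)2 (1.0 equiv), 3 (1.2 equiv), MeOH, rt; aq HCl work-up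
Reagents that add atoms: none
Why: Base-mediated formal [3+3] chromene annulation of a formylresorcinol with an enal (aldol-type C-alkylation at C3, dehydration, oxa-6π electrocyclisation), in which the blocked O-4 leaves only a hydroxyl ortho to the formyl group to become the pyran oxygen, and the symmetry of 2 makes the two choices identical, so one regioisomer should result.

**Step 3**
Reactants: 4 5-(benzyloxy)-7-hydroxy-2,2-dimethyl-2H-chromene-8-carbaldehyde
Product: 5 5,7-dihydroxy-2,2-dimethylchromane-8-carbaldehyde
Conditions: H2 (1 atm), 10 % Pd/C, EtOAc, rt
Reagents that add atoms: none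
Why: Heterogeneous catalytic hydrogenation saturates the chromene C3=C4 bond and hydrogenolyses the benzyl ether in one operation, while the chelated, strongly electron-rich aldehyde should be inert at atmospheric pressure in a neutral aprotic solvent.

**Step 4**
Reactants: 6 2-(2-bromo-4-methoxyphenyl)acetic acid
Product: 7 2-(2-hydroxy-4-methoxyphenyl)acetic acid
Conditions: CuI (10 mol %), 1,10-phenanthroline (20 mol %), KOH (4 equiv), DMSO–H2O (1:1), 100 °C; then aq HCl to pH 2
Reagents that add atoms: potassium hydroxide, [K+].[OH-]
Why: Copper-catalysed Ullmann-type hydroxylation of an aryl bromide, assisted by the neighbouring carboxylate as in the technical preparation of 2-hydroxyphenylacetic acid, so that the position of the halogen fixes the 2-OH/4-OMe pattern without any selective methylation of a resorcinol.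

**Step 5**
Reactants: 5 5,7-dihydroxy-2,2-dimethylchromane-8-carbaldehyde; 7 2-(2-hydroxy-4-methoxyphenyl)acetic acid
Product: 8 5-acetoxy-9-(2-acetoxy-4-methoxyphenyl)-2,2-dimethyl-3,4-dihydro-2H,8H-pyrano[2,3-f]chromen-8-one (a 7-acetoxy-3-arylcoumarin with ring E fused through O at coumarin C5 and CH2 at C6)
Conditions: Ac2O (excess), Et3N (3 equiv), 110 °C
Reagents that add atoms: acetic anhydride, CC(=O)OC(C)=O
Why: Perkin–Oglialoro condensation of a salicylaldehyde with an arylacetic acid, in which C=C formation between the activated CH2 of 7 and the formyl group of 5 is followed by lactonisation through the only ortho hydroxyl of 5 (ring B), and the two phenols not used are acetylated in the same pot.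

**Step 6**
Reactants: 8 the coumarin diacetate
Product: 9 9-(2-hydroxy-4-methoxyphenyl)-2,2-dimethyl-3,4-dihydro-2H,8H-pyrano[2,3-f]chromene-5,8-diol (the 2H-chromen-2-ol lactol, racemic at the hemiacetal carbon, all phenols free)
Conditions: DIBAL-H (6 equiv), CH2Cl2, −78 °C; aq Rochelle salt; used crude
Reagents that add atoms: none
Why: Partial lactone reduction with DIBAL-H, a known route from coumarins to 2H-chromen-2-ols because the aluminium hemiacetal survives at −78 °C, with the excess reagent cleaving both aryl acetates reductively so that no separate deprotection is needed.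

**Step 7**
Reactants: 9 the lactol
Product: 13 (6aS,11aS)-3-hydroxy-9-methoxypterocarpan bearing the 2,2-dimethyldihydropyran ring E at C1 (O) and C2 (CH2), via isoflavylium ion 10 (not isolated), via ring-closed enol ether 11 (not isolated), via cis-fused oxocarbenium ion 12 (not isolated)
Conditions: the enantiomer of TRIP (10 mol %) that gives the (6aS,11aS) pterocarpan, 5 Å MS, toluene–CH2Cl2 (3:1), −20 °C, 30 min; then di-tert-butyl Hantzsch ester (1.1 equiv) by syringe pump over 6 h, −20 → 0 °C; recrystallisation (EtOAc–heptane)
Reagents that add atoms: none
Why: Proposed new method: the chiral acid ionises lactol 9 to the aromatic cation 10, the 2'-OH (O11) of 10 adds reversibly to C11a to give the neutral enol ether 11, whose only stereocentre is erased at every ring opening, the acid then protonates C6a of one enantiomer of 11, and the Hantzsch ester reduces C6 of the resulting contact ion pair 12 irreversibly, so that both enantiomers of 11 drain into one product (dynamic kinetic resolution). The closest known reaction types are the phosphoric acid/Hantzsch ester transfer hydrogenation of 1-benzopyrylium ions released from 2H-chromen-2-ols, the activation of enol ethers as oxocarbenium phosphates, and the racemic hydride reduction of 2'-hydroxyisoflavylium salts to pterocarpans; their combination into one enantioselective cascade is untested. Ring C closes by 5-exo-trig attack of O11 on the C11a=C11b quinone-methide canonical form of 10, a mode that is 5-endo only with respect to the C6a=C11a form and is unproblematic for capture of a delocalised cation. C6a is set by the face to which the phosphate, anchored by hydrogen bonds to the free 3-OH and to O11, delivers its proton, and C11a is tied to it because only the cis-fused 6/5 oxocarbenium ion is attainable, the trans-fused one being heavily strained. The step needs O11–C11a closure before any hydride reaches C11a, which the substrate secures through the peri ring-E oxygen on C1 and the flanking ring D that screen C11a from the bulky ester but not from the intramolecular phenol, helped by the low acid loading and the slow feed of reductant that keep free 10 scarce. Two leaks are harmless: addition of O11 to C6 is reversible, and hydride that reaches C6 early leaves an electron-rich styrene that the same acid protonates at C6a and that closes the same ring.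

**Compound list**
1 | 2,4,6-trihydroxybenzaldehyde | O=Cc1c(O)cc(O)cc1O | starting material
2 | 4-(benzyloxy)-2,6-dihydroxybenzaldehyde | O=Cc1c(O)cc(OCc2ccccc2)cc1O | intermediate
3 | 3-methylbut-2-enal (prenal) | CC(C)=CC=O | starting material
4 | 5-(benzyloxy)-7-hydroxy-2,2-dimethyl-2H-chromene-8-carbaldehyde | O=Cc1c(O)cc(OCc2ccccc2)c2C=CC(C)(C)Oc12 | intermediate
5 | 5,7-dihydroxy-2,2-dimethylchromane-8-carbaldehyde | O=Cc1c(O)cc(O)c2CCC(C)(C)Oc12 | intermediate
6 | 2-(2-bromo-4-methoxyphenyl)acetic acid | COc1ccc(CC(O)=O)c(Br)c1 | starting material
7 | 2-(2-hydroxy-4-methoxyphenyl)acetic acid | COc1ccc(CC(O)=O)c(O)c1 | intermediate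
8 | 5-acetoxy-9-(2-acetoxy-4-methoxyphenyl)-2,2-dimethyl-3,4-dihydro-2H,8H-pyrano[2,3-f]chromen-8-one | CC(=O)Oc1cc2OC(=O)C(c3ccc(OC)cc3OC(C)=O)=Cc2c4OC(C)(C)CCc14 | intermediate
9 | 9-(2-hydroxy-4-methoxyphenyl)-2,2-dimethyl-3,4-dihydro-2H,8H-pyrano[2,3-f]chromene-5,8-diol (lactol, racemic) | COc1ccc(c(O)c1)C1=Cc2c(OC1O)cc(O)c1CCC(C)(C)Oc21 | intermediate
10 | 2'-hydroxyisoflavylium ion with ring E and free 7-OH (counter-ion: the TRIP phosphate) | COc1ccc(-c2c[o+]c3cc(O)c4CCC(C)(C)Oc4c3c2)c(O)c1 | intermediate
11 | ring-closed C6=C6a enol ether (racemising at C11a) | COc1ccc2c(c1)OC1c3c(cc(O)c4c3OC(C)(C)CC4)OC=C21 | intermediate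
12 | cis-fused O5=C6 oxocarbenium ion, spatial arrangement at C6a and C11a as in 13 (counter-ion: the TRIP phosphate) | COc1ccc2c(c1)O[C@@H]1c3c(cc(O)c4c3OC(C)(C)CC4)[O+]=C[C@H]21 | intermediate
13 | (6aS,11aS)-3-hydroxy-9-methoxypterocarpan with ring E at C1 (O) and C2 (CH2), CNP0207547.1 | COc1ccc2c(c1)O[C@@H]1c3c(cc(O)c4c3OC(C)(C)CC4)OC[C@H]21 | target

**Step count**
Total step count: 7
Longest linear sequence: 6 (steps 1, 2, 3, 5, 6, 7)

**Steps most likely to fail**

1. Step 7.
   - What may go wrong: hydride may be delivered to C11a of the free cation before ring C has closed. Enantiofacial discrimination in the C6a protonation may be weak. Acid-induced reopening of ring C in the product may lead to over-reduction.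
   - Fallback: hydride delivery, ring closure and stereochemical selection are separated into known operations.
   - Setting out from 9, ionic reduction of the lactol with Et3SiH (1.0 equiv)/CF3CO2H in CH2Cl2 at −40 °C should give the 2'-hydroxyisoflav-3-ene F1.
   - Catalytic TsOH in CH2Cl2 at rt then protonates this vinylogous phenol at C6a, and O11 captures the C11a cation (acid-induced cyclisation of an isoflavene to a pterocarpan). This should give the racemic cis-pterocarpan F2.
   - Preparative SFC on a polysaccharide chiral phase separates the enantiomers and returns to the route at 13.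

2. Step 6.
   - What may go wrong: hydride may be consumed unselectively. The aluminium phenoxides released from the acetates deactivate the lactone, and forcing the reaction leads to ring opening and over-reduction to the allylic alcohol. The lactol may also ionise during isolation.
   - Fallback: the reduction is run on a substrate whose only reducible group is the lactone.
   - Setting out from 8, methanolysis (cat. K2CO3, MeOH, 0 °C) should give the dihydroxycoumarin F3.
   - TBSCl/imidazole in DMF gives the bis-silyl ether F4.
   - DIBAL-H (1.1 equiv, toluene, −78 °C) gives the bis-silyl lactol F5.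
   - TBAF buffered with AcOH in THF at 0 °C frees both phenols and returns to the route at 9.

3. Step 2.
   - What may go wrong: C-alkylation of the formyl-deactivated ring may be sluggish. A second annulation may occur on the remaining hydroxyl. Prenal may self-condense.
   - Fallback: the C5 unit is brought in at the alkane oxidation level by C-prenylation instead of enal condensation.
   - Setting out from 2, prenyl bromide with aqueous KOH at 0 °C → rt should give the C-prenyl aldehyde F6.
   - Catalytic TsOH in toluene at 80 °C adds the only adjacent free hydroxyl across the prenyl double bond (Markovnikov hydroalkoxylation) to give the benzyl-protected chromane aldehyde F7.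
   - Hydrogenolysis (H2, Pd/C, EtOAc) returns to the route at 5.

**Further compounds**
F1 | step 7 | 2'-hydroxyisoflav-3-ene with ring E and free 7-OH | COc1ccc(c(O)c1)C1=Cc2c(OC1)cc(O)c1CCC(C)(C)Oc21
F2 | step 7 | racemic cis-pterocarpan (both enantiomers written) | COc1ccc2c(c1)O[C@@H]1c3c(cc(O)c4c3OC(C)(C)CC4)OC[C@H]21.COc1ccc2c(c1)O[C@H]1c3c(cc(O)c4c3OC(C)(C)CC4)OC[C@@H]21
F3 | step 6 | 5-hydroxy-9-(2-hydroxy-4-methoxyphenyl)-2,2-dimethyl-3,4-dihydro-2H,8H-pyrano[2,3-f]chromen-8-one | COc1ccc(c(O)c1)C1=Cc2c(OC1=O)cc(O)c1CCC(C)(C)Oc21
F4 | step 6 | bis(tert-butyldimethylsilyl) ether of F3 | COc1ccc(c(O[Si](C)(C)C(C)(C)C)c1)C1=Cc2c(OC1=O)cc(O[Si](C)(C)C(C)(C)C)c1CCC(C)(C)Oc21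
F5 | step 6 | bis(tert-butyldimethylsilyl) ether of lactol 9 (racemic) | COc1ccc(c(O[Si](C)(C)C(C)(C)C)c1)C1=Cc2c(OC1O)cc(O[Si](C)(C)C(C)(C)C)c1CCC(C)(C)Oc21
F6 | step 2 | 4-(benzyloxy)-2,6-dihydroxy-3-(3-methylbut-2-en-1-yl)benzaldehyde | O=Cc1c(O)cc(OCc2ccccc2)c(CC=C(C)C)c1O
F7 | step 2 | 5-(benzyloxy)-7-hydroxy-2,2-dimethylchromane-8-carbaldehyde | O=Cc1c(O)cc(OCc2ccccc2)c2CCC(C)(C)Oc12
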